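The readings were generated by integration with constants of no real substance; scatter was added.

Each substrate molecule charged stands as substrate, target or isomer of the product, and the midnight readings keep near that balance, summing to 104% at 50.0 s.

| setting | spring | midnight | ash | maple | cedar | alder |
|---|---|---|---|---|---|---|
| substrate | 1.5 M | 1.5 M | 1.5 M | 1.5 M | 1.5 M | 1.5 M |
| partner | 0.80 M | 1.8 M | 1.20 M | 1.20 M | 1.20 M | 1.20 M |
| temperature | 38 °C | 54 °C | 45 °C | 30 °C |  | 60 °C |
| remark | run made earlier | run made earlier |  |  | at 60 °C until 2.0 min, from then on at 30 °C |  |
| time |  |  | 2.5 min | 2.5 min | 2.5 min | 2.5 min |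

| run | time / s | target / % | isomer of the product / % | substrate / % |
|---|---|---|---|---|
| spring | 10.0 | 13 | 0 | 84 |
| spring | 12.0 | 19 | 1 | 86 |
| spring | 15.0 | 17 | 1 | 80 |
| spring | 25.0 | 25 | 0 | 73 |
| spring | 40.0 | 33 | 2 | 65 |
| spring | 60.0 | 38 | 2 | 58 |
| spring | 90.0 | 41 | 5 | 55 |
| midnight | 10.0 | 44 | 4 | 52 |
| midnight | 15.0 | 54 | 2 | 45 |
| midnight | 25.0 | 62 | 7 | 33 |
| midnight | 30.0 | 64 | 10 | 30 |
| midnight | 50.0 | 69 | 10 | 25 |
| midnight | 60.0 | 66 | 7 | 30 |

(standard deviation of a reading: 2 percentage points)

- what was read earlier has a scatter of 2 percentage points, one standard deviation

1. the flask that comes out highest in share of target in all that became target or isomer of the product, or "all alike" when all lie within 1.5 percentage points (ash / maple / cedar / alder / all alike)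
2. share of target in all that became target or isomer of the product, ash
3. share of target in all that became target or isomer of the product, maple
4. share of target in all that became target or isomer of the product, cedar
5. share of target in all that became target or isomer of the product, alder

A molecule choosing once at a fork with fixed odds leaves isomer per target constant. Yet in midnight that ratio reads 0.0612 over the first pair of readings, mean time 12.5 s, and 0.136 over the last three, mean time 46.7 s, which is twice as much.

I clear this up by following the molecule. Midnight's substrate reads 30%, 25% and 30% over those last three readings, no longer falling, so I take target to come apart again, and each return to the fork is a fresh chance at isomer. The ratio then counts minutes spent as target. Its rate of rise, 0.131 min⁻¹, is what I carry: the drift, the gain in isomer per target per minute. It rests on readings with a scatter of 2 percentage points, and the isomer numbers among them are small. If both routes take one substrate and one partner, the drift holds no charge, so I carry it across charges; it was read at 54 °C, and I leave it unscaled for the 60 °C of alder and of cedar's first stretch.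

For alder this gives a ratio of 0.361 at 2.5 min, a share of 73.5%. For cedar at the change, 2.0 min, it gives 0.295, a share of 77.2%, and I expect the cold stretch to lift that slightly. For ash and maple I have no reckoning of my own.

The forecast says maple, with ash 91%, maple 95%, cedar 88% and alder 86%, calling isomer “either parallel or a capped slow leak from target”. On alder and cedar my reckoning stands lower than the forecast.

The simulation gives maple, with ash 92.1%, maple 95.2%, cedar 78.3% and alder 72.6%.

    substrate + partner ⇌ target (K = 2.31 M⁻¹, k = 4.06 M⁻¹ min⁻¹, Ea = 44.0 kJ mol⁻¹, ΔH = −75.0 kJ mol⁻¹)
    substrate + partner ⇌ isomer of the product (K = 181 M⁻¹, k = 0.271 M⁻¹ min⁻¹, Ea = 53.0 kJ mol⁻¹, ΔH = 5.00 kJ mol⁻¹)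
    partner → decomposed reagent (k = 0.0467 min⁻¹, Ea = 109 kJ mol⁻¹)
    (constants at 60 °C)

Alder ends with isomer per target at 0.378, against my 0.361. In alder the forward making of target outruns the forward loss to isomer 15 to one at the asked time, as at the start (the selectivity factor), and half of the making's turnover up to the asked time is done by 0.0556 min, far sooner than the 2.5 min the flask stands.

Alder stopped at 40 s: the drift gives a ratio of 0.121, a share of 89.2%. The computed share there is 88.3%.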